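**Retrosynthetic overview**

1. The bicyclo[3.3.1]nonane-2,4,9-trione is opened at two bonds at once, C4–C5 (Claisen/Dieckmann acylation) and C1–C8 (enol plus tertiary cation). This leads back to one acyclic, fully substituted 3,5,7-triketo ester carrying a lavandulyl chain on the benzoyl-bearing carbon.
2. In the forward direction both rings form in one flask: ring A (the phloroglucinol-level trione) first, ring B second; the monocyclic trione is not isolated.
3. The triketo ester is built by polyanion chemistry from methyl 2,4-diprenyl-3,5-dioxohexanoate: terminal alkylation with (S)-lavandulyl iodide, then terminal benzoylation.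
4. The dioxo ester comes from methyl acetoacetate (two prenylations, one γ-acetylation). The iodide comes from an Evans deconjugative prenylation of the senecioyl imide, reduction and iodination.
5. The one stereocenter brought in, C7, steers C1 and C5 in the chair-like ring-B closure.

Assumption: the target SMILES is one enol tautomer of the 2,4,9-trione; C1–C9 in the text are the bicyclo[3.3.1]nonane locants of 16 (C1, C3, C7 prenylated, C5 benzoylated, C8 gem-dimethyl).

**Route**

Step 1
Reactants: 1 (4S)-4-benzyl-1,3-oxazolidin-2-one; 2 3-methylbut-2-enoyl chloride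
Product: 3 (4S)-4-benzyl-3-(3-methylbut-2-enoyl)-1,3-oxazolidin-2-one
Conditions: n-BuLi, THF, −78 °C; then 2, −78 to 0 °C
Reagents that add atoms: none
Why: N-acylation of the lithiated oxazolidinone by the acid chloride (Evans imide formation); no stereocenter is created.

Step 2
Reactants: 3 (4S)-4-benzyl-3-(3-methylbut-2-enoyl)-1,3-oxazolidin-2-one; 4 1-bromo-3-methylbut-2-ene (prenyl bromide)
Product: 5 (4S)-4-benzyl-3-[(2S)-5-methyl-2-(prop-1-en-2-yl)hex-4-enoyl]-1,3-oxazolidin-2-one
Conditions: NaN(SiMe3)2 (1.05 equiv), THF, −78 °C; then 4, −78 to −40 °C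
Reagents that add atoms: none
Why: Evans asymmetric alkylation in the deconjugative mode: γ-deprotonation gives the chelated (Z)-dienolate, which is alkylated at the α-carbon on the face away from the benzyl group, setting the (S) center that becomes C7 and moving the alkene into the isopropenyl position.

Step 3
Reactants: 5 (4S)-4-benzyl-3-[(2S)-5-methyl-2-(prop-1-en-2-yl)hex-4-enoyl]-1,3-oxazolidin-2-one
Product: 6 (2S)-5-methyl-2-(prop-1-en-2-yl)hex-4-en-1-ol ((S)-lavandulol)
Conditions: LiBH4, H2O (1 equiv), Et2O, 0 °C
Reagents that add atoms: none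
Why: Reductive cleavage of the imide at the exocyclic carbonyl by LiBH4 gives the primary alcohol without epimerising the β,γ-unsaturated center or touching the alkenes, and returns the auxiliary.

Step 4
Reactants: 6 (2S)-5-methyl-2-(prop-1-en-2-yl)hex-4-en-1-ol
Product: 7 (3S)-3-(iodomethyl)-2,6-dimethylhepta-1,5-diene ((S)-lavandulyl iodide)
Conditions: PPh3, I2, imidazole, CH2Cl2, 0 °C
Reagents that add atoms: iodine, [I][I]
Why: Appel-type iodination converts the primary alcohol to the iodide by SN2 at CH2, leaving the adjacent stereocenter and both alkenes untouched.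

Step 5
Reactants: 8 methyl 3-oxobutanoate (methyl acetoacetate); 4 1-bromo-3-methylbut-2-ene (2.2 equiv in two portions)
Product: 9 methyl 7-methyl-2-(3-methylbut-2-en-1-yl)-3-oxooct-6-enoate
Conditions: NaH, THF, 0 °C; n-BuLi, 0 °C; 4 (1.0 equiv), 0 °C; then 4 (1.2 equiv), 23 to 45 °C
Reagents that add atoms: none
Why: Weiler dianion chemistry: the γ-carbanion is alkylated first, and the remaining β-keto ester enolate is then C-alkylated at the α-carbon by the second portion of the allylic bromide on warming.

Step 6
Reactants: 9 methyl 7-methyl-2-(3-methylbut-2-en-1-yl)-3-oxooct-6-enoate; 10 N-methoxy-N-methylacetamide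
Product: 11 methyl 2,4-bis(3-methylbut-2-en-1-yl)-3,5-dioxohexanoate
Conditions: LiN(i-Pr)2 (2.2 equiv, commercial solution), THF, −78 to 0 °C; 10, −78 to 0 °C; aq. HCl
Reagents that add atoms: none
Why: Claisen-type γ-acylation of the β-keto ester dianion by a Weinreb amide, whose chelated tetrahedral adduct survives until the acidic quench and so prevents proton transfer and double addition.

Step 7
Reactants: 11 methyl 2,4-bis(3-methylbut-2-en-1-yl)-3,5-dioxohexanoate; 7 (3S)-3-(iodomethyl)-2,6-dimethylhepta-1,5-diene; 12 N-methoxy-N-methylbenzamide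
Product: 14 methyl (8R)-6-benzoyl-11-methyl-2,4-bis(3-methylbut-2-en-1-yl)-3,5-dioxo-8-(prop-1-en-2-yl)dodec-10-enoate, via alkylated dioxo ester 13 (not isolated)
Conditions: LiN(i-Pr)2 (3.1 equiv), THF, −78 to 0 °C; 7, DMPU, −40 to 0 °C; LiN(i-Pr)2 (1.2 equiv), −78 °C; 12, −78 to 0 °C; aq. HCl
Reagents that add atoms: none
Why: Sequential polyketide-trianion chemistry: the terminal, least stabilised carbanion is alkylated by the primary iodide (SN2), one more equivalent of base regenerates a carbanion at the same carbon, and this is C-benzoylated by the Weinreb amide; the stereocenter is remote and untouched (its descriptor changes from S to R only through the CIP priorities).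

Step 8
Reactants: 14 methyl (8R)-6-benzoyl-11-methyl-2,4-bis(3-methylbut-2-en-1-yl)-3,5-dioxo-8-(prop-1-en-2-yl)dodec-10-enoate
Product: 16 (1R,5S,7R)-5-benzoyl-4-hydroxy-8,8-dimethyl-1,3,7-tris(3-methylbut-2-en-1-yl)bicyclo[3.3.1]non-3-ene-2,9-dione, via monocyclic trione 15 (not isolated)
Conditions: KOC(CH3)3 (2.05 equiv), THF, 0 to 23 °C; evaporate; HCO2H, 23 °C
Reagents that add atoms: none
Why: Proposed new method: two equivalents of a non-nucleophilic base give the dienolate in which the benzoyl-bearing carbon C5 closes onto the methyl ester to form ring A (Dieckmann/Claisen cyclization; closest known type is the base-mediated Claisen cyclization of 3,5,7-triketo esters to acylphloroglucinols), and the released methoxide is consumed by the acidic C3–H of trione 15 so it cannot cleave the benzoyl group; on switching to formic acid the isopropenyl group is protonated to the tertiary C8 cation, which the enol carbon C1 captures through a chair transition state with the C7 prenyl group equatorial to form ring B (closest known type is the biomimetic formic acid-mediated cation–olefin cyclization of lavandulyl-bearing dearomatized acylphloroglucinols), so C7 (R) fixes C1 (R) and C5 (S), while any O-cyclized tert-alkyl enol ether can re-ionise in the acid and drain to the irreversible C–C product.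

**Compound list**

1 | (4S)-4-benzyl-1,3-oxazolidin-2-one | O=C1N[C@@H](Cc2ccccc2)CO1 | starting material
2 | 3-methylbut-2-enoyl chloride | CC(C)=CC(Cl)=O | starting material
3 | (4S)-4-benzyl-3-(3-methylbut-2-enoyl)-1,3-oxazolidin-2-one | CC(C)=CC(=O)N1[C@@H](Cc2ccccc2)COC1=O | intermediate
4 | 1-bromo-3-methylbut-2-ene | CC(C)=CCBr | starting material
5 | (4S)-4-benzyl-3-[(2S)-5-methyl-2-(prop-1-en-2-yl)hex-4-enoyl]-1,3-oxazolidin-2-one | CC(C)=CC[C@@H](C(C)=C)C(=O)N1[C@@H](Cc2ccccc2)COC1=O | intermediate
6 | (2S)-5-methyl-2-(prop-1-en-2-yl)hex-4-en-1-ol | OC[C@@H](CC=C(C)C)C(C)=C | intermediate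
7 | (3S)-3-(iodomethyl)-2,6-dimethylhepta-1,5-diene | IC[C@@H](CC=C(C)C)C(C)=C | intermediate
8 | methyl 3-oxobutanoate | COC(=O)CC(C)=O | starting material
9 | methyl 7-methyl-2-(3-methylbut-2-en-1-yl)-3-oxooct-6-enoate (racemic) | COC(=O)C(CC=C(C)C)C(=O)CCC=C(C)C | intermediate
10 | N-methoxy-N-methylacetamide | CON(C)C(C)=O | starting material
11 | methyl 2,4-bis(3-methylbut-2-en-1-yl)-3,5-dioxohexanoate (epimer and enol mixture) | COC(=O)C(CC=C(C)C)C(=O)C(CC=C(C)C)C(C)=O | intermediate
12 | N-methoxy-N-methylbenzamide | CON(C)C(=O)c1ccccc1 | starting material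
13 | methyl (8S)-11-methyl-2,4-bis(3-methylbut-2-en-1-yl)-3,5-dioxo-8-(prop-1-en-2-yl)dodec-10-enoate | COC(=O)C(CC=C(C)C)C(=O)C(CC=C(C)C)C(=O)CC[C@@H](CC=C(C)C)C(C)=C | intermediate
14 | methyl (8R)-6-benzoyl-11-methyl-2,4-bis(3-methylbut-2-en-1-yl)-3,5-dioxo-8-(prop-1-en-2-yl)dodec-10-enoate (C2, C4, C6 epimer and enol mixture) | COC(=O)C(CC=C(C)C)C(=O)C(CC=C(C)C)C(=O)C(C(=O)c1ccccc1)C[C@@H](CC=C(C)C)C(C)=C | intermediate
15 | 2-benzoyl-2-[(2R)-5-methyl-2-(prop-1-en-2-yl)hex-4-en-1-yl]-4,6-bis(3-methylbut-2-en-1-yl)cyclohexane-1,3,5-trione (drawn as triketo form) | O=C1C(CC=C(C)C)C(=O)C(CC=C(C)C)C(=O)C1(C(=O)c2ccccc2)C[C@@H](CC=C(C)C)C(C)=C | intermediate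
16 | (1R,5S,7R)-5-benzoyl-4-hydroxy-8,8-dimethyl-1,3,7-tris(3-methylbut-2-en-1-yl)bicyclo[3.3.1]non-3-ene-2,9-dione | CC(C)=CCC1=C(O)[C@]2(C(=O)c3ccccc3)C[C@@H](CC=C(C)C)C(C)(C)[C@](CC=C(C)C)(C1=O)C2=O | target

**Step count and risks**

Total steps: 8. Longest linear sequence: 6 steps (1, 2, 3, 4, 7, 8).

Most likely to fail, in order:

Step 8. Risks are lactone or aldol closure instead of the Claisen closure, loss of the benzoyl group from the monocyclic trione 15, O- instead of C-capture of the cation, chroman formation from the prenyl groups in acid, and the 7-epimer. Fallback, setting out from 14 and returning at 16: the dipotassium salt of 15 is made as above, neutralised cold and O-methylated at once with Me3SiCHN2 (CH3OH/toluene, 0 °C) to the central methyl enol ether 2-benzoyl-5-methoxy-2-[(2R)-5-methyl-2-(prop-1-en-2-yl)hex-4-en-1-yl]-4,6-bis(3-methylbut-2-en-1-yl)cyclohex-4-ene-1,3-dione F1. Its two flanks still interconvert by dienol tautomerism, so the stereoconvergence is kept. Isolated F1 is cyclised in HCO2H to the bicyclic methyl enol ether (1R,5R,7R)-5-benzoyl-2-methoxy-8,8-dimethyl-1,3,7-tris(3-methylbut-2-en-1-yl)bicyclo[3.3.1]non-2-ene-4,9-dione F2 (same spatial arrangement as 16). The methyl group is then removed with LiCl in DMSO at 120 °C to give 16. This replaces the one-flask double closure by a stepwise, enol-protected sequence.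

Step 7. Risks are elimination of the β-branched iodide by the strongly basic trianion and incomplete second deprotonation. Fallback, setting out from 7 and returning at 13: the lithium enolate of amide 10 (LiN(i-Pr)2, THF, −78 °C) is alkylated with 7 to give the homologated Weinreb amide (4S)-N-methoxy-N,7-dimethyl-4-(prop-1-en-2-yl)oct-6-enamide F3. F3 acylates the dianion of 9 under the conditions of step 6 to give 13 directly. 13 is then isolated and benzoylated in a separate operation (LiN(i-Pr)2, 12) to reach 14. This swaps the trianion alkylation for an amide-enolate alkylation and a convergent acylation.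

Step 6. Risk is sluggish acylation at the hindered secondary γ-carbanion. Fallback, setting out from 9 and returning at 11: the dianion of 9 is added to acetaldehyde (THF, −78 °C) to give the aldol methyl 5-hydroxy-2,4-bis(3-methylbut-2-en-1-yl)-3-oxohexanoate F4. The secondary alcohol is then oxidised with Dess–Martin periodinane (CH2Cl2, NaHCO3) to give 11. This replaces the acylation by aldol addition and oxidation.

**Further compounds**

F1 | step 8 | 2-benzoyl-5-methoxy-2-[(2R)-5-methyl-2-(prop-1-en-2-yl)hex-4-en-1-yl]-4,6-bis(3-methylbut-2-en-1-yl)cyclohex-4-ene-1,3-dione | COC1=C(CC=C(C)C)C(=O)C(C(=O)c2ccccc2)(C[C@@H](CC=C(C)C)C(C)=C)C(=O)C1CC=C(C)C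
F2 | step 8 | (1R,5R,7R)-5-benzoyl-2-methoxy-8,8-dimethyl-1,3,7-tris(3-methylbut-2-en-1-yl)bicyclo[3.3.1]non-2-ene-4,9-dione | COC1=C(CC=C(C)C)C(=O)[C@]2(C(=O)c3ccccc3)C[C@@H](CC=C(C)C)C(C)(C)[C@@]1(CC=C(C)C)C2=O
F3 | step 7 | (4S)-N-methoxy-N,7-dimethyl-4-(prop-1-en-2-yl)oct-6-enamide | CON(C)C(=O)CC[C@@H](CC=C(C)C)C(C)=C
F4 | step 6 | methyl 5-hydroxy-2,4-bis(3-methylbut-2-en-1-yl)-3-oxohexanoate | COC(=O)C(CC=C(C)C)C(=O)C(CC=C(C)C)C(C)O
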